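Add the two columns of each row of Friday's run first. Their sum has a plain zero of the scale: substrate that turned into target and nothing else would keep it at 100 percent.

| flask | substrate | gas phase | remark | time |
|---|---|---|---|---|
| Friday's | 5 mM | 3 mM (held) | the very flask that is asked about, followed so far |  |
| flask | 5.0 mM | 3.0 mM (held) |  | 5.0 min |

Friday's run (percent of the substrate charged)

| time / s | target / % | substrate / % |
|---|---|---|
| 15.0 | 52 | 48 |
| 25.0 | 78 | 16 |
| 40.0 | 92 | 2 |
| 50.0 | 85 | 3 |

(standard deviation of a reading: 1.5 percentage points)

- at the start none of the gas phase is in solution

- blue: doubling the transfer coefficient of the gas phase, all else as stated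
- violet: doubling the saturation concentration of gas phase, all else as stated

- the target standing at 5.0 min, as a percentage of the substrate charged
- the change that raises the amount of target at 5.0 min, in percent of the substrate charged most ("none" if none brings more than 2 percentage points) (blue / violet / none)
- amount of target at 5.0 min, in percent of the substrate charged, after violet

Read the rows downward. The sum stands at 100% at 15.0 s, at 94.0% at 25.0 s, at 94.0% at 40.0 s and at 88.0% at 50.0 s, so material is leaving for something outside these columns.

Now read the last two rows across. Substrate reads 2% and 3%, hardly any of the charge, while target falls from 92% to 85%. Take that fall as first-order in c(target), and call the result the loss constant, a pseudo-first-order constant: 0.00791 s⁻¹. It is a rough reading, a drop of 7 percentage points against a scatter of 1.5 points per reading.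

My reckoning carries it from 50.0 s to 5.0 min and gives 11.8%. If the constant doubles with the saturation, violet leaves 1.63%, and I expect no gain from either change.

The forecast gives 20%, more than mine, with none as the best change and 4% after violet, holding that “Both changes bring the gas on sooner or higher, so neither helps”.

The flask gives 7.91% at 5.0 min, 3.9 points below my reckoning. The best change is none: blue moves target by −3.4 points, violet by −7.5 points, leaving 0.401%. In this flask at 2.50 min, c(dissolved gas) stands at 74.4% of saturation. Use the loss constant again on this flask: carried from the 35.5% of target at 2.50 min to 5.00 min, it gives 10.8%, more than the 7.91% computed.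

    gas phase ⇌ dissolved gas, rate k1*(csat - [dissolved gas]) (kL = 0.0759 s⁻¹)
    substrate + dissolved gas → target (k = 187 L mol⁻¹ s⁻¹)
    dissolved gas + target → over-reacted product (k = 4.24 L mol⁻¹ s⁻¹)
    dissolved gas → decomposed reagent (k = 0.00705 s⁻¹)
    dissolved gas ⇌ dormant form (K = 5.40, k = 0.0140 s⁻¹)

Read the same flask at 80 s instead: the loss constant from 50.0 s gives 67.0%, and the computed target there is 67.2%.

(The readings come from a simulation on assumed constants; noise was put on by code.)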